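**Retrosynthetic overview**
- Last bond: phthalide C3–CH2, made by a nickel-catalysed enantioconvergent radical hydroalkylation that joins racemic 3-bromo-5,7-dimethoxyphthalide to the terminal olefin of the finished spiroketal and sets C3.
- Bromophthalide ⇐ lactol ⇐ directed ortho-formylation of N,N-diethyl-2,4-dimethoxybenzamide ⇐ Friedel–Crafts carbamoylation of 1,3-dimethoxybenzene ⇐ resorcinol.
- Spiroketal olefin ⇐ acetone dimethylhydrazone alkylated twice, with (S)-propylene oxide and (S)-2-(hex-5-enyl)oxirane, then acid.
- (S)-2-(Hex-5-enyl)oxirane ⇐ (S)-epichlorohydrin + pent-4-enylmagnesium bromide.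
- Ring order: phthalide lactone ring (step 3), both spiroketal rings together (step 5), fragments joined last (step 6).

Assumption: the spiro carbon equilibrates under acid with little intrinsic bias, so step 5 gives both spiro epimers in roughly equal amounts; the (5S) epimer is isolated by chromatography (AgNO3–silica or preparative HPLC if plain silica fails), the (5R) epimer is re-equilibrated (PPTS, CH2Cl2) and recycled, and step 6 is kept base-buffered so C5 is not scrambled.

**Step 1**
Reactants: 1 resorcinol
Product: 2 1,3-dimethoxybenzene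
Conditions: MeI, K2CO3, acetone, reflux
Reagents that add atoms: iodomethane, CI
Why: Williamson ether synthesis; both phenoxides are O-methylated and no stereocentre is involved.

**Step 2**
Reactants: 2 1,3-dimethoxybenzene
Product: 3 N,N-diethyl-2,4-dimethoxybenzamide
Conditions: Et2NCOCl, AlCl3, ClCH2CH2Cl, 0 → 50 °C
Reagents that add atoms: N,N-diethylcarbamoyl chloride, CCN(CC)C(Cl)=O
Why: Friedel–Crafts carbamoylation at C4, which is para to one methoxy group and ortho to the other and is the most nucleophilic unhindered position, so the future lactone carbonyl carbon enters where it is needed.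

**Step 3**
Reactants: 3 N,N-diethyl-2,4-dimethoxybenzamide
Product: 5 3-hydroxy-5,7-dimethoxy-2-benzofuran-1(3H)-one (racemic lactol), via formyl amide 4 (not isolated)
Conditions: s-BuLi, TMEDA, THF, −78 °C; DMF, −78 °C → rt; then 6 M aq. HCl, 70 °C
Reagents that add atoms: N,N-dimethylformamide, CN(C)C=O; water, O
Why: Directed ortho metalation, in which the diethylamide steers s-BuLi/TMEDA to C6, DMF formylates, and the neighbouring aldehyde then assists acid hydrolysis of the amide so the acid closes on it as the lactol; the lactol carbon is racemic and is erased in step 6.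

**Step 4**
Reactants: 6 5-bromopent-1-ene; 7 (S)-epichlorohydrin
Product: 10 (S)-2-(hex-5-en-1-yl)oxirane, via Grignard reagent 8 (not isolated), via chlorohydrin 9 (not isolated)
Conditions: Mg, THF, 40 °C; then 7, CuI (5 mol %), THF, −40 → 0 °C; then 5 M aq. NaOH, rt
Reagents that add atoms: magnesium, [Mg] (stays only in intermediate 8)
Why: Copper-catalysed Grignard opening of the epoxide at its unsubstituted carbon followed by intramolecular Williamson closure of the chlorohydrin; the stereocentre is never touched, so (S)-epichlorohydrin gives the (S)-epoxide.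

**Step 5**
Reactants: 11 acetone N,N-dimethylhydrazone; 12 (S)-propylene oxide; 10 (S)-2-(hex-5-en-1-yl)oxirane
Product: 16 (2S,5S,7S)-2-(hex-5-en-1-yl)-7-methyl-1,6-dioxaspiro[4.4]nonane, via hydroxy hydrazone 13 (not isolated), via dihydroxy hydrazone 14 (not isolated), via keto diol 15 (not isolated)
Conditions: n-BuLi, THF, −78 → 0 °C; 12, 0 °C → rt; n-BuLi, −78 → 0 °C; 10, 0 °C → rt; then 3 M aq. HCl, pentane, rt; chromatography
Reagents that add atoms: water, O (its oxygen stays only in intermediate 15)
Why: Corey–Enders hydrazone alkylation run twice, each aza-enolate opening an epoxide at its CH2 terminus (the second lithiation goes to the remaining methyl group), so the carbinol centres are carried over unchanged as 2S and 8S, and acid hydrolysis with spiroketalisation then closes both rings, with the spiro carbon set under thermodynamic control and the (5S) epimer isolated.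

**Step 6**
Reactants: 5 3-hydroxy-5,7-dimethoxy-2-benzofuran-1(3H)-one; 16 (2S,5S,7S)-2-(hex-5-en-1-yl)-7-methyl-1,6-dioxaspiro[4.4]nonane
Product: 18 (3S)-5,7-dimethoxy-3-{6-[(2S,5S,7S)-7-methyl-1,6-dioxaspiro[4.4]nonan-2-yl]hexyl}-2-benzofuran-1(3H)-one, via bromophthalide 17 (not isolated)
Conditions: SOBr2, CH2Cl2, 0 °C → rt, evaporate (PhMe chase); then 16, NiBr2(MeOCH2CH2OMe) (10 mol %), Ph-BOX (12 mol %; the antipode that gives the 3S phthalide), (EtO)3SiH, K3PO4·H2O, DMA/THF, 0 °C
Reagents that add atoms: thionyl bromide, O=S(Br)Br (its bromine stays only in intermediate 17)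
Why: Proposed new method: SOBr2 turns the lactol into the racemic cyclic 1-bromoalkyl ester 17 (the intramolecular counterpart of aldehyde + acyl bromide); a chiral nickel hydride formed from the silane adds anti-Markovnikov to the terminal olefin of 16 to give a primary alkylnickel, low-valent nickel abstracts bromine from either enantiomer of 17 to give one planar benzylic α-acyloxy radical, and capture of that radical by the chiral alkylnickel followed by reductive elimination from trivalent nickel forms C3–CH2 and sets C3 as (S) under catalyst control; the closest known reaction types are nickel-hydride enantioconvergent hydroalkylation of terminal olefins with racemic acyclic 1-bromoalkyl esters and nickel/pybox enantioconvergent Negishi alkylation of racemic 1-haloindanes, and the sense of induction is not predictable here, so it is checked on 3-bromophthalide + oct-1-ene and the handedness of the ligand is chosen accordingly.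

**Compound list**
1 | resorcinol | Oc1cccc(O)c1 | starting material
2 | 1,3-dimethoxybenzene | COc1cccc(OC)c1 | intermediate
3 | N,N-diethyl-2,4-dimethoxybenzamide | CCN(CC)C(=O)c1ccc(OC)cc1OC | intermediate
4 | N,N-diethyl-2-formyl-4,6-dimethoxybenzamide | CCN(CC)C(=O)c1c(C=O)cc(OC)cc1OC | intermediate
5 | 3-hydroxy-5,7-dimethoxy-2-benzofuran-1(3H)-one, racemic | COc1cc(OC)c2c(c1)C(O)OC2=O | intermediate
6 | 5-bromopent-1-ene | C=CCCCBr | starting material
7 | (S)-epichlorohydrin | ClC[C@@H]1CO1 | starting material
8 | pent-4-enylmagnesium bromide | C=CCCC[Mg]Br | intermediate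
9 | (S)-1-chlorooct-7-en-2-ol | ClC[C@@H](O)CCCCC=C | intermediate
10 | (S)-2-(hex-5-en-1-yl)oxirane | C=CCCCC[C@H]1CO1 | intermediate
11 | acetone N,N-dimethylhydrazone | CC(C)=NN(C)C | starting material
12 | (S)-propylene oxide | C[C@H]1CO1 | starting material
13 | (S)-5-(2,2-dimethylhydrazinylidene)hexan-2-ol, present in the flask as its lithium alkoxide | C[C@H](O)CCC(C)=NN(C)C | intermediate
14 | (2S,8S)-5-(2,2-dimethylhydrazinylidene)tetradec-13-ene-2,8-diol, present in the flask as its dilithium dialkoxide until the acid is added | C[C@H](O)CCC(=NN(C)C)CC[C@@H](O)CCCCC=C | intermediate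
15 | (2S,8S)-2,8-dihydroxytetradec-13-en-5-one | C[C@H](O)CCC(=O)CC[C@@H](O)CCCCC=C | intermediate
16 | (2S,5S,7S)-2-(hex-5-en-1-yl)-7-methyl-1,6-dioxaspiro[4.4]nonane | C=CCCCC[C@H]1CC[C@]2(CC[C@H](C)O2)O1 | intermediate
17 | 3-bromo-5,7-dimethoxy-2-benzofuran-1(3H)-one, racemic | COc1cc(OC)c2c(c1)C(Br)OC2=O | intermediate
18 | (3S)-5,7-dimethoxy-3-{6-[(2S,5S,7S)-7-methyl-1,6-dioxaspiro[4.4]nonan-2-yl]hexyl}-2-benzofuran-1(3H)-one | COc1cc(OC)c2c(c1)[C@H](CCCCCC[C@H]1CC[C@]3(CC[C@H](C)O3)O1)OC2=O | target

**Step count**
Total: 6 steps. Longest linear sequence: 4 steps (1 → 2 → 3 → 6); the spiroketal branch is 3 steps (4 → 5 → 6).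

**Three steps most likely to fail**

Step 6 is the main risk. A cyclic, aryl-substituted 1-bromoalkyl ester has not been used in this coupling, so low enantioselectivity, reduction of 17 to the parent phthalide, radical dimerisation or hydrolysis of 17 back to 5 could each defeat it. The fallback replaces the radical coupling by a catalyst-controlled polar addition; it sets out from 5 and 16 and comes back at 18. Lactol 5 is opened and esterified (MeI, K2CO3, DMF) to methyl 2-formyl-4,6-dimethoxybenzoate F1. Olefin 16 is hydroborated with Et2BH to diethyl{6-[(2S,5S,7S)-7-methyl-1,6-dioxaspiro[4.4]nonan-2-yl]hexyl}borane F2, and boron–zinc exchange with ZnEt2 gives bis{6-[(2S,5S,7S)-7-methyl-1,6-dioxaspiro[4.4]nonan-2-yl]hexyl}zinc F3. With Ti(OCHMe2)4 and catalytic (1R,2R)-N,N'-bis(trifluoromethylsulfonyl)cyclohexane-1,2-diamine (toluene, −20 °C), F3 transfers one alkyl group to the Si face of the aldehyde of F1. This gives methyl 2-[(1S)-1-hydroxy-7-[(2S,5S,7S)-7-methyl-1,6-dioxaspiro[4.4]nonan-2-yl]heptyl]-4,6-dimethoxybenzoate F4 as its zinc alkoxide, which lactonises to 18 on mild buffered work-up. The ligand-to-face assignment is by analogy with simple aryl aldehydes and would be confirmed on a model.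

Step 5 is the second risk. The second lithiation and epoxide opening on a substrate that already carries an alkoxide may be slow or unselective, and the spiro epimers may not separate at this stage; in that case the mixture is carried on and 18 is separated from its spiro epimer by preparative HPLC. The fallback changes the ketone synthon from a hydrazone to an alkyne; it sets out from 12 and 10 and comes back at 16. Propargyl bromide (BrCC#C) with two equivalents of n-BuLi and TMEDA gives 1,3-dilithiopropyne F5, whose propargylic carbon opens 12 to the dilithium salt of (S)-hex-5-yn-2-ol F6. The remaining acetylide opens 10 (THF/DMPU, rt) and NH4Cl work-up gives (2S,8S)-tetradec-13-en-5-yne-2,8-diol F7. Catalytic AuCl(PPh3) and AgOSO2CF3 in CH2Cl2 then add both hydroxyl groups to the same alkyne carbon (5-exo and 5-endo) to give 16 together with its spiro epimer, handled as in the main route.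

Step 2 is the third risk. AlCl3 may cleave the methoxy group ortho to the new carbonyl, or the weakly electrophilic carbamoyl chloride may convert poorly. The fallback reverses the polarity of the arene; it sets out from 2 and comes back at 3. NBS in MeCN gives 1-bromo-2,4-dimethoxybenzene F8, bromine–lithium exchange with n-BuLi (THF, −78 °C) gives (2,4-dimethoxyphenyl)lithium F9, and quenching with Et2NCOCl gives 3.

**Further compounds**
F1 | step 6 | methyl 2-formyl-4,6-dimethoxybenzoate | COC(=O)c1c(C=O)cc(OC)cc1OC
F2 | step 6 | diethyl{6-[(2S,5S,7S)-7-methyl-1,6-dioxaspiro[4.4]nonan-2-yl]hexyl}borane | CCB(CC)CCCCCC[C@H]1CC[C@]2(CC[C@H](C)O2)O1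
F3 | step 6 | bis{6-[(2S,5S,7S)-7-methyl-1,6-dioxaspiro[4.4]nonan-2-yl]hexyl}zinc | [Zn](CCCCCC[C@H]1CC[C@]2(CC[C@H](C)O2)O1)CCCCCC[C@H]1CC[C@]2(CC[C@H](C)O2)O1
F4 | step 6 | methyl 2-[(1S)-1-hydroxy-7-[(2S,5S,7S)-7-methyl-1,6-dioxaspiro[4.4]nonan-2-yl]heptyl]-4,6-dimethoxybenzoate, zinc alkoxide in the flask | COC(=O)c1c(OC)cc(OC)cc1[C@@H](O)CCCCCC[C@H]1CC[C@]2(CC[C@H](C)O2)O1
F5 | step 5 | 1,3-dilithiopropyne | [Li]CC#C[Li]
F6 | step 5 | dilithium salt of (S)-hex-5-yn-2-ol | [Li]C#CCC[C@H](C)O[Li]
F7 | step 5 | (2S,8S)-tetradec-13-en-5-yne-2,8-diol | C[C@H](O)CCC#CC[C@@H](O)CCCCC=C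
F8 | step 2 | 1-bromo-2,4-dimethoxybenzene | COc1ccc(Br)c(OC)c1
F9 | step 2 | (2,4-dimethoxyphenyl)lithium | [Li]c1ccc(OC)cc1OC
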